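**Overview**

Germacrane numbering is used (lactone O on C6, C7 ring fusion, C8 methacrylate, C9 acetate, C14 formyl on C10, C15 hydroxymethyl on C4). Everything rests on closing the ten-membered carbocycle last, at C9–C10, by an intramolecular Nozaki–Hiyama–Kishi coupling. The step exploits the allylic carbinol C9 next to the ring-cis C1=C10 alkene: a (Z)-alkenyl iodide (C10) adds to an α-methacryloyloxy aldehyde (C9), forming the ring, the C9–C10 bond and the C9 stereocentre at once, with the alkene geometry carried in from the iodide. The precursor is an open-chain trans-α-methylene-γ-butyrolactone (C6–C8 set by butenolide Barbier allylation and Mitsunobu inversion) with C14 masked as acetal and O15 silylated.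

Key step: step 15

Remark (assumptions): TBS = tert-butyldimethylsilyl, TBDPS = tert-butyldiphenylsilyl. (Pent-4-en-1-yl)triphenylphosphonium bromide, (TBSO)acetaldehyde and 2-(bromomethyl)acrylic acid are taken as catalogue chemicals. The butenolide Barbier step is assumed to follow the closed chair transition state (7,8-anti), which is why C8 is inverted in step 12.

**Route**

Step 1
Reactants: 1 (pent-4-en-1-yl)triphenylphosphonium bromide; 2 ethyl chloroformate; 3 (TBSO)acetaldehyde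
Product: 5 ethyl (2E)-2-(but-3-en-1-yl)-4-(TBSO)but-2-enoate, via stabilised ylide 4 (not isolated)
Conditions: NaHMDS (2 equiv), THF, −78 °C; 2, −78 → 0 °C; then 3, reflux
Reagents that add atoms: none
Why: Acylation of the non-stabilised ylide by the chloroformate (the second equivalent of base re-forms the ylide) gives ester ylide 4, and its Wittig olefination should be E-selective (ester trans to the CH2OTBS carbon), which fixes C4=C5 with C3 and C6 cis.

Step 2
Reactants: 5 ethyl (2E)-2-(but-3-en-1-yl)-4-(TBSO)but-2-enoate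
Product: 6 (2E)-2-(but-3-en-1-yl)-4-(TBSO)but-2-en-1-ol
Conditions: DIBAL-H (2.2 equiv), CH2Cl2, −78 °C; Rochelle salt work-up
Reagents that add atoms: none
Why: DIBAL 1,2-reduction of the conjugated ester gives the allylic alcohol (O15) and leaves the silyl ether and both alkenes untouched.

Step 3
Reactants: 6 (2E)-2-(but-3-en-1-yl)-4-(TBSO)but-2-en-1-ol
Product: 7 (2E)-2-(but-3-en-1-yl)-1-(TBDPSO)-4-(TBSO)but-2-ene
Conditions: TBDPSCl, imidazole, DMF, rt
Reagents that add atoms: tert-butyl(chloro)diphenylsilane, CC(C)(C)[Si](Cl)(c1ccccc1)c1ccccc1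
Why: Standard silylation puts on O15 a TBDPS group that should outlast the later acid and fluoride steps in which the TBS ethers are removed.

Step 4
Reactants: 7 (2E)-2-(but-3-en-1-yl)-1-(TBDPSO)-4-(TBSO)but-2-ene; 8 (E)-but-2-enal (crotonaldehyde)
Product: 9 (2E,6E)-8-(TBSO)-6-[(TBDPSO)methyl]octa-2,6-dienal
Conditions: Hoveyda–Grubbs II (5 mol %), 8 (5 equiv), CH2Cl2, 40 °C
Reagents that add atoms: none
Why: Olefin cross-metathesis of the terminal alkene with crotonaldehyde should give the E-enal (C1=C10–C14) while the trisubstituted C4=C5 alkene stays inert.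

Step 5
Reactants: 9 (2E,6E)-8-(TBSO)-6-[(TBDPSO)methyl]octa-2,6-dienal
Product: 10 (2Z,6E)-2-iodo-8-(TBSO)-6-[(TBDPSO)methyl]octa-2,6-dienal
Conditions: I2, DMAP (0.2 equiv), K2CO3, THF/H2O (1:1), rt
Reagents that add atoms: iodine, II
Why: Amine-catalysed (Baylis–Hillman-type) α-iodination: DMAP adds at C1, the enolate is iodinated at C10 and elimination returns the alkene with CHO trans to C2, i.e. the (Z)-iodide with I cis to C2.

Step 6
Reactants: 10 (2Z,6E)-2-iodo-8-(TBSO)-6-[(TBDPSO)methyl]octa-2,6-dienal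
Product: 11 (2E,6Z)-7-iodo-8,8-dimethoxy-3-[(TBDPSO)methyl]octa-2,6-dien-1-ol
Conditions: HC(OMe)3, camphorsulfonic acid (10 mol %), MeOH, 0 °C → rt
Reagents that add atoms: trimethyl orthoformate, COC(OC)OC; methanol, CO
Why: Acid-catalysed acetalisation of the electrophilic α-iodo aldehyde, with methanolysis of the primary allylic TBS ether (O6) in the same pot; the TBDPS ether should survive.

Step 7
Reactants: 11 (2E,6Z)-7-iodo-8,8-dimethoxy-3-[(TBDPSO)methyl]octa-2,6-dien-1-ol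
Product: 12 (2E,6Z)-7-iodo-8,8-dimethoxy-3-[(TBDPSO)methyl]octa-2,6-dienal
Conditions: MnO2 (excess), CH2Cl2, rt
Reagents that add atoms: none
Why: Neutral MnO2 oxidation of the primary allylic alcohol should give the C6 enal without isomerising C4=C5 or touching the acetal.

Step 8
Reactants: 12 (2E,6Z)-7-iodo-8,8-dimethoxy-3-[(TBDPSO)methyl]octa-2,6-dienal
Product: 13 (3S,4E,8Z)-9-iodo-10,10-dimethoxy-5-[(TBDPSO)methyl]deca-1,4,8-trien-3-ol
Conditions: divinylzinc (from CH2=CHMgBr and ZnCl2, salt-free), (−)-DAIB (10 mol %), toluene, 0 °C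
Reagents that add atoms: vinylmagnesium bromide, C=C[Mg]Br
Why: Amino-alcohol-catalysed enantioselective addition of an organozinc to an aldehyde; the (−)-DAIB–zinc complex should deliver vinyl to the Si face, as in its dialkylzinc additions, and so set the (S)-carbinol at C6.

Step 9
Reactants: 13 (3S,4E,8Z)-9-iodo-10,10-dimethoxy-5-[(TBDPSO)methyl]deca-1,4,8-trien-3-ol; 14 2-(bromomethyl)prop-2-enoic acid
Product: 15 (3S,4E,8Z)-9-iodo-10,10-dimethoxy-5-[(TBDPSO)methyl]deca-1,4,8-trien-3-yl 2-(bromomethyl)prop-2-enoate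
Conditions: DCC, DMAP (5 mol %), CH2Cl2, 0 °C
Reagents that add atoms: none
Why: Steglich esterification; the allylic bromide should be tolerated when DMAP is kept catalytic and the temperature low.

Step 10
Reactants: 15 (3S,4E,8Z)-9-iodo-10,10-dimethoxy-5-[(TBDPSO)methyl]deca-1,4,8-trien-3-yl 2-(bromomethyl)prop-2-enoate
Product: 16 (5R)-3-(bromomethyl)-5-{(1E,5Z)-6-iodo-7,7-dimethoxy-2-[(TBDPSO)methyl]hepta-1,5-dien-1-yl}furan-2(5H)-one
Conditions: Grubbs II (5–10 mol %), CH2Cl2 (5 mM), 40 °C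
Reagents that add atoms: none
Why: Ring-closing metathesis between the vinyl group and the 1,1-disubstituted acrylate closes the butenolide with loss of ethene; the trisubstituted alkenes should not engage and C6 is untouched.

Step 11
Reactants: 16 (5R)-3-(bromomethyl)-5-{(1E,5Z)-6-iodo-7,7-dimethoxy-2-[(TBDPSO)methyl]hepta-1,5-dien-1-yl}furan-2(5H)-one; 3 (TBSO)acetaldehyde
Product: 18 (4R,5R)-4-[(1R)-1-hydroxy-2-(TBSO)ethyl]-5-{(1E,5Z)-6-iodo-7,7-dimethoxy-2-[(TBDPSO)methyl]hepta-1,5-dien-1-yl}-3-methylideneoxolan-2-one, via allylzinc bromide 17 (not isolated)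
Conditions: Zn dust, THF/sat. aq. NH4Cl (2:1), 0 °C → rt, 3 (3 equiv)
Reagents that add atoms: none
Why: Barbier allylation: the allylzinc should react at its γ-carbon C7 (SE2') through a closed chair transition state on the face anti to the C6 substituent, which sets C7 trans to C5 and unveils the exocyclic methylene, while the E-type reagent with the aldehyde residue equatorial gives the 7,8-anti (8R) carbinol.

Step 12
Reactants: 18 (4R,5R)-4-[(1R)-1-hydroxy-2-(TBSO)ethyl]-5-{(1E,5Z)-6-iodo-7,7-dimethoxy-2-[(TBDPSO)methyl]hepta-1,5-dien-1-yl}-3-methylideneoxolan-2-one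
Product: 19 (1S)-2-(TBSO)-1-[(2R,3S)-2-{(1E,5Z)-6-iodo-7,7-dimethoxy-2-[(TBDPSO)methyl]hepta-1,5-dien-1-yl}-4-methylidene-5-oxooxolan-3-yl]ethyl 2-methylprop-2-enoate
Conditions: PPh3, DIAD, methacrylic acid, toluene, 0 °C → rt
Reagents that add atoms: methacrylic acid, C=C(C)C(=O)O
Why: Mitsunobu esterification: SN2 attack of methacrylate on the alkoxyphosphonium ion should invert C8 to the required 8S configuration while installing the ester.

Step 13
Reactants: 19 (1S)-2-(TBSO)-1-[(2R,3S)-2-{(1E,5Z)-6-iodo-7,7-dimethoxy-2-[(TBDPSO)methyl]hepta-1,5-dien-1-yl}-4-methylidene-5-oxooxolan-3-yl]ethyl 2-methylprop-2-enoate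
Product: 20 (1S)-2-hydroxy-1-[(2R,3S)-2-{(1E,5Z)-6-iodo-7,7-dimethoxy-2-[(TBDPSO)methyl]hepta-1,5-dien-1-yl}-4-methylidene-5-oxooxolan-3-yl]ethyl 2-methylprop-2-enoate
Conditions: HF·pyridine, pyridine, THF, 0 °C
Reagents that add atoms: none
Why: Buffered HF·pyridine should cleave the primary TBS ether (O9) much faster than the TBDPS ether, and the weakly acidic medium keeps 1,2-acyl migration slow.

Step 14
Reactants: 20 (1S)-2-hydroxy-1-[(2R,3S)-2-{(1E,5Z)-6-iodo-7,7-dimethoxy-2-[(TBDPSO)methyl]hepta-1,5-dien-1-yl}-4-methylidene-5-oxooxolan-3-yl]ethyl 2-methylprop-2-enoate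
Product: 21 (1S)-2-oxo-1-[(2R,3S)-2-{(1E,5Z)-6-iodo-7,7-dimethoxy-2-[(TBDPSO)methyl]hepta-1,5-dien-1-yl}-4-methylidene-5-oxooxolan-3-yl]ethyl 2-methylprop-2-enoate
Conditions: Dess–Martin periodinane, NaHCO3, CH2Cl2, 0 °C; used at once
Reagents that add atoms: none
Why: Dess–Martin oxidation under buffered conditions should give the α-acyloxy aldehyde (C9) without epimerising C8.

Step 15
Reactants: 21 (1S)-2-oxo-1-[(2R,3S)-2-{(1E,5Z)-6-iodo-7,7-dimethoxy-2-[(TBDPSO)methyl]hepta-1,5-dien-1-yl}-4-methylidene-5-oxooxolan-3-yl]ethyl 2-methylprop-2-enoate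
Product: 23 (3aS,4S,5S,6E,10E,11aR)-6-(dimethoxymethyl)-5-hydroxy-3-methylidene-2-oxo-10-[(TBDPSO)methyl]-2,3,3a,4,5,8,9,11a-octahydrocyclodeca[b]furan-4-yl 2-methylprop-2-enoate, via alkenylchromium(III) species 22 (not isolated)
Conditions: CrCl2 (10 equiv), NiCl2 (0.1 equiv), degassed DMSO, rt, slow addition of 21 (final 2 mM)
Reagents that add atoms: none
Why: Ni(0) inserts into the C10–I bond, the alkenyl group is passed to Cr(III), and the (Z)-alkenylchromium adds 1,2 to the C9 aldehyde; the closest known reaction type is the Nozaki–Hiyama–Kishi macrocyclisation of alkenyl iodide–aldehydes to nine- and ten-membered carbocycles. The ten-membered ring closes in the 10-exo-trig mode (C10 attacks the C9 carbonyl, whose oxygen stays outside the new ring). The C1=C10 geometry is carried over from the iodide, so C2 and C9 end cis, and this cis-alkene, the cis C4=C5 alkene and the trans-lactone hold the two chain ends close. The new C9 centre is controlled by C8: C10 should attack anti to the C8–O bond with the chromium-bound carbonyl oxygen turned to the periphery of the forming ring (anti to C7) and H9 inside, which gives the 8,9-threo (9S) alcohol with H8 and H9 anti. The step needs chemoselectivity for the aldehyde over the two enoates and the acetal, which organochromium(III) reagents provide, and ring closure over dimerisation, which high dilution secures. The acyclic Felkin–Anh preference favours the C9 epimer, so this facial selectivity is the main risk of the route.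

Step 16
Reactants: 23 (3aS,4S,5S,6E,10E,11aR)-6-(dimethoxymethyl)-5-hydroxy-3-methylidene-2-oxo-10-[(TBDPSO)methyl]-2,3,3a,4,5,8,9,11a-octahydrocyclodeca[b]furan-4-yl 2-methylprop-2-enoate
Product: 24 (3aS,4S,5S,6E,10E,11aR)-5-(acetyloxy)-6-(dimethoxymethyl)-3-methylidene-2-oxo-10-[(TBDPSO)methyl]-2,3,3a,4,5,8,9,11a-octahydrocyclodeca[b]furan-4-yl 2-methylprop-2-enoate
Conditions: Ac2O, pyridine, DMAP (cat.), CH2Cl2, 0 °C
Reagents that add atoms: acetic anhydride, CC(=O)OC(C)=O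
Why: Acylation of the secondary allylic alcohol with retention should give the C9 acetate.

Step 17
Reactants: 24 (3aS,4S,5S,6E,10E,11aR)-5-(acetyloxy)-6-(dimethoxymethyl)-3-methylidene-2-oxo-10-[(TBDPSO)methyl]-2,3,3a,4,5,8,9,11a-octahydrocyclodeca[b]furan-4-yl 2-methylprop-2-enoate
Product: 25 (3aS,4S,5S,6E,10E,11aR)-5-(acetyloxy)-6-formyl-10-(hydroxymethyl)-3-methylidene-2-oxo-2,3,3a,4,5,8,9,11a-octahydrocyclodeca[b]furan-4-yl 2-methylprop-2-enoate (CNP0147326.4)
Conditions: 48% aq. HF, MeCN, 0 °C → rt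
Reagents that add atoms: water, O
Why: Aqueous HF should hydrolyse the allylic dimethyl acetal to the C14 enal and remove the TBDPS ether from O15 in one operation; the esters, the lactone and the allylic acetate are stable to acid.

**Compound list**

1 | (pent-4-en-1-yl)triphenylphosphonium bromide | C=CCCC[P+](c1ccccc1)(c1ccccc1)c1ccccc1.[Br-] | starting material
2 | ethyl chloroformate | CCOC(=O)Cl | starting material
3 | (tert-butyldimethylsilyloxy)acetaldehyde | O=CCO[Si](C)(C)C(C)(C)C | starting material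
4 | ethyl 2-(triphenylphosphoranylidene)hex-5-enoate (stabilised ylide) | CCOC(=O)C(CCC=C)=P(c1ccccc1)(c1ccccc1)c1ccccc1 | intermediate
5 | ethyl (2E)-2-(but-3-en-1-yl)-4-(TBSO)but-2-enoate | CCOC(=O)/C(CCC=C)=C/CO[Si](C)(C)C(C)(C)C | intermediate
6 | (2E)-2-(but-3-en-1-yl)-4-(TBSO)but-2-en-1-ol | OC/C(CCC=C)=C/CO[Si](C)(C)C(C)(C)C | intermediate
7 | (2E)-2-(but-3-en-1-yl)-1-(TBDPSO)-4-(TBSO)but-2-ene | C=CCC/C(CO[Si](c1ccccc1)(c1ccccc1)C(C)(C)C)=C\CO[Si](C)(C)C(C)(C)C | intermediate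
8 | (E)-but-2-enal (crotonaldehyde) | C/C=C/C=O | starting material
9 | (2E,6E)-8-(TBSO)-6-[(TBDPSO)methyl]octa-2,6-dienal | O=C/C=C/CC/C(CO[Si](c1ccccc1)(c1ccccc1)C(C)(C)C)=C\CO[Si](C)(C)C(C)(C)C | intermediate
10 | (2Z,6E)-2-iodo-8-(TBSO)-6-[(TBDPSO)methyl]octa-2,6-dienal | O=C/C(I)=C/CC/C(CO[Si](c1ccccc1)(c1ccccc1)C(C)(C)C)=C\CO[Si](C)(C)C(C)(C)C | intermediate
11 | (2E,6Z)-7-iodo-8,8-dimethoxy-3-[(TBDPSO)methyl]octa-2,6-dien-1-ol | COC(OC)/C(I)=C/CC/C(CO[Si](c1ccccc1)(c1ccccc1)C(C)(C)C)=C\CO | intermediate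
12 | (2E,6Z)-7-iodo-8,8-dimethoxy-3-[(TBDPSO)methyl]octa-2,6-dienal | COC(OC)/C(I)=C/CC/C(CO[Si](c1ccccc1)(c1ccccc1)C(C)(C)C)=C\C=O | intermediate
13 | (3S,4E,8Z)-9-iodo-10,10-dimethoxy-5-[(TBDPSO)methyl]deca-1,4,8-trien-3-ol | C=C[C@H](O)/C=C(\CC/C=C(\I)C(OC)OC)CO[Si](c1ccccc1)(c1ccccc1)C(C)(C)C | intermediate
14 | 2-(bromomethyl)prop-2-enoic acid | C=C(CBr)C(=O)O | starting material
15 | (3S,4E,8Z)-9-iodo-10,10-dimethoxy-5-[(TBDPSO)methyl]deca-1,4,8-trien-3-yl 2-(bromomethyl)prop-2-enoate | C=C(CBr)C(=O)O[C@@H](C=C)/C=C(\CC/C=C(\I)C(OC)OC)CO[Si](c1ccccc1)(c1ccccc1)C(C)(C)C | intermediate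
16 | (5R)-3-(bromomethyl)-5-{(1E,5Z)-6-iodo-7,7-dimethoxy-2-[(TBDPSO)methyl]hepta-1,5-dien-1-yl}furan-2(5H)-one | O=C1O[C@H](/C=C(\CC/C=C(\I)C(OC)OC)CO[Si](c2ccccc2)(c2ccccc2)C(C)(C)C)C=C1CBr | intermediate
17 | allylzinc bromide derived from 16 (ZnBr in place of Br) | O=C1O[C@H](/C=C(\CC/C=C(\I)C(OC)OC)CO[Si](c2ccccc2)(c2ccccc2)C(C)(C)C)C=C1C[Zn]Br | intermediate
18 | (4R,5R)-4-[(1R)-1-hydroxy-2-(TBSO)ethyl]-5-{(1E,5Z)-6-iodo-7,7-dimethoxy-2-[(TBDPSO)methyl]hepta-1,5-dien-1-yl}-3-methylideneoxolan-2-one | O[C@@H](CO[Si](C)(C)C(C)(C)C)[C@H]1C(=C)C(=O)O[C@@H]1/C=C(/CO[Si](c2ccccc2)(c2ccccc2)C(C)(C)C)CC/C=C(\I)C(OC)OC | intermediate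
19 | (1S)-2-(TBSO)-1-[(2R,3S)-2-{(1E,5Z)-6-iodo-7,7-dimethoxy-2-[(TBDPSO)methyl]hepta-1,5-dien-1-yl}-4-methylidene-5-oxooxolan-3-yl]ethyl 2-methylprop-2-enoate | C=C(C)C(=O)O[C@H](CO[Si](C)(C)C(C)(C)C)[C@H]1C(=C)C(=O)O[C@@H]1/C=C(/CO[Si](c2ccccc2)(c2ccccc2)C(C)(C)C)CC/C=C(\I)C(OC)OC | intermediate
20 | (1S)-2-hydroxy-1-[(2R,3S)-2-{(1E,5Z)-6-iodo-7,7-dimethoxy-2-[(TBDPSO)methyl]hepta-1,5-dien-1-yl}-4-methylidene-5-oxooxolan-3-yl]ethyl 2-methylprop-2-enoate | C=C(C)C(=O)O[C@H](CO)[C@H]1C(=C)C(=O)O[C@@H]1/C=C(/CO[Si](c2ccccc2)(c2ccccc2)C(C)(C)C)CC/C=C(\I)C(OC)OC | intermediate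
21 | (1S)-2-oxo-1-[(2R,3S)-2-{(1E,5Z)-6-iodo-7,7-dimethoxy-2-[(TBDPSO)methyl]hepta-1,5-dien-1-yl}-4-methylidene-5-oxooxolan-3-yl]ethyl 2-methylprop-2-enoate | C=C(C)C(=O)O[C@H](C=O)[C@H]1C(=C)C(=O)O[C@@H]1/C=C(/CO[Si](c2ccccc2)(c2ccccc2)C(C)(C)C)CC/C=C(\I)C(OC)OC | intermediate
22 | (Z)-alkenylchromium(III) dichloride derived from 21 (CrCl2 in place of I at C10) | C=C(C)C(=O)O[C@H](C=O)[C@H]1C(=C)C(=O)O[C@@H]1/C=C(/CO[Si](c2ccccc2)(c2ccccc2)C(C)(C)C)CC/C=C(\[Cr](Cl)Cl)C(OC)OC | intermediate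
23 | (3aS,4S,5S,6E,10E,11aR)-6-(dimethoxymethyl)-5-hydroxy-3-methylidene-2-oxo-10-[(TBDPSO)methyl]-2,3,3a,4,5,8,9,11a-octahydrocyclodeca[b]furan-4-yl 2-methylprop-2-enoate | C=C(C)C(=O)O[C@H]1[C@H]2C(=C)C(=O)O[C@@H]2/C=C(/CO[Si](c3ccccc3)(c3ccccc3)C(C)(C)C)CC/C=C(/C(OC)OC)[C@@H]1O | intermediate
24 | (3aS,4S,5S,6E,10E,11aR)-5-(acetyloxy)-6-(dimethoxymethyl)-3-methylidene-2-oxo-10-[(TBDPSO)methyl]-2,3,3a,4,5,8,9,11a-octahydrocyclodeca[b]furan-4-yl 2-methylprop-2-enoate | C=C(C)C(=O)O[C@H]1[C@H]2C(=C)C(=O)O[C@@H]2/C=C(/CO[Si](c3ccccc3)(c3ccccc3)C(C)(C)C)CC/C=C(/C(OC)OC)[C@@H]1OC(C)=O | intermediate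
25 | (3aS,4S,5S,6E,10E,11aR)-5-(acetyloxy)-6-formyl-10-(hydroxymethyl)-3-methylidene-2-oxo-2,3,3a,4,5,8,9,11a-octahydrocyclodeca[b]furan-4-yl 2-methylprop-2-enoate (CNP0147326.4) | C=C(C)C(=O)O[C@H]1[C@H]2C(=C)C(=O)O[C@@H]2/C=C(/CO)CC/C=C(/C=O)[C@@H]1OC(C)=O | target

**Step count and risks**

Total step count: 17. Longest linear sequence: 17 (the route is fully linear; 2, 3, 8 and 14 are bought).

Steps most likely to fail:

1. Step 15 (ring closure). The process at risk is facial selectivity at the C9 aldehyde, because the acyclic Felkin–Anh bias opposes the ring-derived preference; slow closure would also allow dimerisation or protonation of the alkenylchromium. Fallback: the cyclisation of 21 is run without regard to the C9 outcome, so that the product contains the C9 epimer of 23, (3aS,4S,5R,6E,10E,11aR)-5-hydroxy macrocycle F1. The carbinol mixture is oxidised with Dess–Martin periodinane/NaHCO3 to the cross-conjugated C9 ketone, (3aS,4S,6Z,10E,11aR)-2,5-dioxo macrocycle F2. C9 is then set by reagent-controlled 1,2-reduction ((S)-Me-CBS, catecholborane, toluene, −78 °C), in which the alkenyl side should act as the large group and give the 9S alcohol. The fallback sets out from 21 and comes back to the route at 23.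

2. Step 12 (Mitsunobu inversion). The process at risk is E2 elimination across C7–C8, or no substitution at the β-branched carbinol. Fallback: from 18 the alcohol is converted with chloromethanesulfonyl chloride/pyridine (0 °C) into the (1R)-chloromethanesulfonate of 18 F3, with retention. This preformed leaving group is then displaced with inversion by caesium methacrylate and 18-crown-6 in toluene at 40–60 °C, an SN2 substitution with a weakly basic carboxylate and no phosphonium intermediates. The fallback sets out from 18 and comes back to the route at 19.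

3. Step 8 (enantioselective vinylation). The process at risk is insufficient enantiofacial discrimination on the β,β-disubstituted enal. Fallback: from 12, vinylmagnesium bromide (THF, −78 °C) gives the racemic carbinol rac-9-iodo-10,10-dimethoxy-5-[(TBDPSO)methyl]deca-1,4,8-trien-3-ol F4. Dess–Martin oxidation gives the cross-conjugated dienone (4E,8Z)-9-iodo-10,10-dimethoxy-5-[(TBDPSO)methyl]deca-1,4,8-trien-3-one F5. CBS reduction ((R)-Me-CBS, BH3·SMe2, −40 °C), with the β,β-disubstituted alkenyl group as the large substituent, should then give the (S)-alcohol. The fallback sets out from 12 and comes back to the route at 13.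

**Further compounds**

F1 | step 15 | (3aS,4S,5R,6E,10E,11aR)-6-(dimethoxymethyl)-5-hydroxy-3-methylidene-2-oxo-10-[(TBDPSO)methyl]-2,3,3a,4,5,8,9,11a-octahydrocyclodeca[b]furan-4-yl 2-methylprop-2-enoate (C9 epimer of 23) | C=C(C)C(=O)O[C@H]1[C@H]2C(=C)C(=O)O[C@@H]2/C=C(/CO[Si](c3ccccc3)(c3ccccc3)C(C)(C)C)CC/C=C(/C(OC)OC)[C@H]1O
F2 | step 15 | (3aS,4S,6Z,10E,11aR)-6-(dimethoxymethyl)-3-methylidene-2,5-dioxo-10-[(TBDPSO)methyl]-2,3,3a,4,5,8,9,11a-octahydrocyclodeca[b]furan-4-yl 2-methylprop-2-enoate | C=C(C)C(=O)O[C@H]1[C@H]2C(=C)C(=O)O[C@@H]2/C=C(/CO[Si](c3ccccc3)(c3ccccc3)C(C)(C)C)CC/C=C(/C(OC)OC)C1=O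
F3 | step 12 | (1R)-2-(TBSO)-1-[(2R,3S)-2-{(1E,5Z)-6-iodo-7,7-dimethoxy-2-[(TBDPSO)methyl]hepta-1,5-dien-1-yl}-4-methylidene-5-oxooxolan-3-yl]ethyl chloromethanesulfonate | ClCS(=O)(=O)O[C@@H](CO[Si](C)(C)C(C)(C)C)[C@H]1C(=C)C(=O)O[C@@H]1/C=C(/CO[Si](c2ccccc2)(c2ccccc2)C(C)(C)C)CC/C=C(\I)C(OC)OC
F4 | step 8 | rac-(4E,8Z)-9-iodo-10,10-dimethoxy-5-[(TBDPSO)methyl]deca-1,4,8-trien-3-ol | C=CC(O)/C=C(\CC/C=C(\I)C(OC)OC)CO[Si](c1ccccc1)(c1ccccc1)C(C)(C)C
F5 | step 8 | (4E,8Z)-9-iodo-10,10-dimethoxy-5-[(TBDPSO)methyl]deca-1,4,8-trien-3-one | C=CC(=O)/C=C(\CC/C=C(\I)C(OC)OC)CO[Si](c1ccccc1)(c1ccccc1)C(C)(C)C
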